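**Plan**
1. Numbering: in each quinolizidinone C1 bears a chain next to C2=O, C3 bears the methyl group, then come C4, N5, C6–C8, C9 (second chain) and C9a. Ring A = C1–C4/N5/C9a, ring B = N5/C6–C9/C9a. Unit 1 (1S,3R,9R,9aR) is unprimed, unit 2 (1S,3R,9S,9aS) is primed.
2. Enabling feature: C9–C9a belongs to the 16-membered carbocycle (C9a, C1, five CH2, C9′, C9a′, C1′, five CH2, C9). Each of its two stereocentres points one substituent out of that ring, N5 on C9a and C8 of ring B on C9, which is the carboxyl/alkenyl pattern of an ester enolate Claisen product.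
3. Cuts, in retrosynthetic order: both ketones to carbinols; N5–C4, N5–C6, N5′–C4′, N5′–C6′; N5 to CO2H; C9–C9a (back to a 20-membered allylic lactone); the lactone acyl–O7 bond; N5′ to CO2H; C9′–C9a′ (open-chain Claisen); the acyl–O7′ ester; C8=C9 and C8′=C9′ (cross-metathesis); the C9a homologation; C1–C2 (aldol).
4. Forward: one building block (15: C9a to C4 plus chain) is used twice and the halves are joined by an ester and a first Claisen. Then come the 20-membered lactone, the 16-membered carbocycle, rings A, B, A′ and B′ together in one fourfold N-alkylation, and finally both ketones.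
5. Stereochemistry: C3/C3′ come from the (R)-Roche ester and C1/C1′ (with the transient C2/C2′) from an Evans syn aldol. C9/C9a and C9′/C9a′ arise by chirality transfer from the C7 (R) and C7′ (S) carbinol carbons (from the two benzyl glycidyl ethers) through E-alkene/Z-ketene acetal chairs. Both Curtius steps retain configuration.
6. The CH2OBn group on C7 (C7′) is C6 (C6′), so each Claisen delivers all carbons of ring B (B′), and unit 2 can stay open, non-basic and fully stereodefined until the end.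

Key step: step 20

Remark on the chemistry: the C2 and C2′ carbinol centres are transient (set syn to C1 by the aldol, erased in step 25), and compounds 1, 4, 5, 16 and 18 are taken as commercial.

**Step 1**
Reactants: 1 methyl (R)-3-hydroxy-2-methylpropanoate
Product: 2 methyl (R)-3-(benzyloxy)-2-methylpropanoate
Conditions: BnOC(=NH)CCl3, TfOH (cat.), CH2Cl2–cyclohexane, 0 °C → rt
Reagents that add atoms: benzyl 2,2,2-trichloroacetimidate, N=C(OCc1ccccc1)C(Cl)(Cl)Cl
Why: Acid-catalysed O-benzylation with the trichloroacetimidate needs no base, so the epimerisable C3 centre should stay intact.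

**Step 2**
Reactants: 2 methyl (R)-3-(benzyloxy)-2-methylpropanoate
Product: 3 (R)-3-(benzyloxy)-2-methylpropanal
Conditions: i-Bu2AlH, CH2Cl2, −78 °C; aq. potassium sodium tartrate
Reagents that add atoms: none
Why: Partial ester reduction with i-Bu2AlH stops at the aluminium hemiacetal at −78 °C and releases the aldehyde on work-up; 3 is used at once to protect C3.

**Step 3**
Reactants: 4 non-8-enoic acid; 5 (R)-4-benzyl-1,3-oxazolidin-2-one
Product: 7 (R)-4-benzyl-3-(non-8-enoyl)-1,3-oxazolidin-2-one, via pivalic mixed anhydride 6 (not isolated)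
Conditions: t-BuCOCl, Et3N, THF, −20 °C; then LiCl, 5, −20 °C → rt
Reagents that add atoms: none
Why: N-acylation of the oxazolidinone through a mixed pivalic anhydride with LiCl/Et3N is the standard mild entry to Evans imides.

**Step 4**
Reactants: 7 (R)-4-benzyl-3-(non-8-enoyl)-1,3-oxazolidin-2-one; 3 (R)-3-(benzyloxy)-2-methylpropanal
Product: 9 (R)-4-benzyl-3-[(2R,3S,4R)-5-(benzyloxy)-2-(hept-6-enyl)-3-hydroxy-4-methylpentanoyl]-1,3-oxazolidin-2-one, via Z-dibutylboron enolate 8 (not isolated)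
Conditions: n-Bu2BOTf, Et3N, CH2Cl2, −78 → 0 °C; 3, −78 → 0 °C; H2O2, MeOH, pH 7 buffer, 0 °C
Reagents that add atoms: none
Why: In this Evans syn aldol the Z-boron enolate reacts through a Zimmerman–Traxler chair on the face left open by the (R)-benzyl group, which sets C1 and C2 and should override the small anti-Felkin bias of the aldehyde to give the all-syn C1–C2–C3 triad.

**Step 5**
Reactants: 9 aldol adduct
Product: 10 3-O-tert-butyldimethylsilyl ether of 9
Conditions: TBSOTf, 2,6-lutidine, CH2Cl2, 0 °C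
Reagents that add atoms: tert-butyldimethylsilyl triflate, CC(C)(C)[Si](C)(C)OS(=O)(=O)C(F)(F)F
Why: Silyl triflate silylation covers the hindered C2 hydroxyl, which would otherwise close a γ-lactone onto the later carboxyl group.

**Step 6**
Reactants: 10 silylated imide
Product: 11 (2R,3S,4R)-5-(benzyloxy)-3-(tert-butyldimethylsilyloxy)-2-(hept-6-enyl)-4-methylpentanoic acid
Conditions: LiOH, H2O2, THF–H2O, 0 °C; aq. Na2SO3; 1 M HCl
Reagents that add atoms: hydrogen peroxide (as LiOOH), OO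
Why: Hydroperoxide attacks the exocyclic imide carbonyl selectively (standard auxiliary removal) without touching C1 or the terminal alkene.

**Step 7**
Reactants: 11 acid
Product: 13 (3R,4S,5R)-6-(benzyloxy)-4-(tert-butyldimethylsilyloxy)-1-diazo-3-(hept-6-enyl)-5-methylhexan-2-one, via isobutyl carbonic anhydride 12 (not isolated)
Conditions: i-BuOCOCl, N-methylmorpholine, THF, −20 °C; CH2N2, Et2O, 0 °C
Reagents that add atoms: diazomethane, C=[N+]=[N-]
Why: This is the first half of an Arndt–Eistert homologation, in which diazomethane is acylated by the mixed anhydride under conditions that leave the α-centre C1 alone.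

**Step 8**
Reactants: 13 diazoketone
Product: 15 methyl (3S)-3-[(1R,2R)-3-(benzyloxy)-1-(tert-butyldimethylsilyloxy)-2-methylpropyl]dec-9-enoate, via ketene 14 (not isolated)
Conditions: AgO2CPh (cat.), Et3N, MeOH, rt, dark
Reagents that add atoms: methanol, CO
Why: In the silver-catalysed Wolff rearrangement C1 migrates with retention, and methanol traps the ketene, which inserts C9a between C1 and the carboxyl carbon.

**Step 9**
Reactants: 16 (S)-benzyl glycidyl ether
Product: 17 (S)-1-(benzyloxy)but-3-en-2-ol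
Conditions: Me3SI, n-BuLi, THF, −10 °C → rt
Reagents that add atoms: trimethylsulfonium iodide (as its methylide), C[S+](C)C.[I-]
Why: In this epoxide-to-allylic-alcohol homologation with excess dimethylsulfonium methylide the ylide opens the terminal carbon and Me2S is eliminated, so the C–O bond at the stereocentre (future C7′) is never broken.

**Step 10**
Reactants: 18 (R)-benzyl glycidyl ether
Product: 19 (R)-1-(benzyloxy)but-3-en-2-ol
Conditions: Me3SI, n-BuLi, THF, −10 °C → rt
Reagents that add atoms: trimethylsulfonium iodide (as its methylide), C[S+](C)C.[I-]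
Why: The same sulfonium methylide homologation in the antipodal series supplies the future C7 centre with retention.

**Step 11**
Reactants: 15 methyl ester with terminal alkene; 17 (S)-1-(benzyloxy)but-3-en-2-ol
Product: 20 methyl (3S,9E,11S)-12-(benzyloxy)-3-[(1R,2R)-3-(benzyloxy)-1-(tert-butyldimethylsilyloxy)-2-methylpropyl]-11-hydroxydodec-9-enoate
Conditions: 17 (3 equiv), second-generation Hoveyda–Grubbs catalyst RuCl2(H2IMes)(=CH-C6H4-2-Oi-Pr) (cat.), CH2Cl2, 40 °C
Reagents that add atoms: none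
Why: Olefin cross-metathesis of an unhindered terminal alkene with a secondary allylic alcohol is E-selective, and the product re-enters the cycle only slowly; this builds C9′=C8′–C7′(OH)–C6′.

**Step 12**
Reactants: 15 methyl ester with terminal alkene; 19 (R)-1-(benzyloxy)but-3-en-2-ol
Product: 21 the (3S,9E,11R) diastereomer of 20
Conditions: 19 (3 equiv), second-generation Hoveyda–Grubbs catalyst RuCl2(H2IMes)(=CH-C6H4-2-Oi-Pr) (cat.), CH2Cl2, 40 °C
Reagents that add atoms: none
Why: The same E-selective cross-metathesis installs C9=C8–C7(OH)–C6 of unit 1 on the second copy of 15.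

**Step 13**
Reactants: 21 hydroxy ester
Product: 22 11-O-triethylsilyl ether of 21
Conditions: Et3SiCl, imidazole, CH2Cl2, 0 °C
Reagents that add atoms: chlorotriethylsilane, CC[Si](Cl)(CC)CC
Why: Standard silylation masks the C7 hydroxyl with a group that can later be removed by dilute acid beside the hindered TBS ethers.

**Step 14**
Reactants: 22 silyl ether ester
Product: 23 (3S,9E,11R)-12-(benzyloxy)-3-[(1R,2R)-3-(benzyloxy)-1-(tert-butyldimethylsilyloxy)-2-methylpropyl]-11-(triethylsilyloxy)dodec-9-enoic acid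
Conditions: LiOH, THF–MeOH–H2O, rt; 0.5 M HCl to pH 5, 0 °C
Reagents that add atoms: lithium hydroxide, [Li+].[OH-]
Why: Saponification of the unbranched-α methyl ester is routine, and both silyl ethers tolerate hydroxide and the cold mild acidification.

**Step 15**
Reactants: 23 acid (C9a′ carboxyl); 20 alcohol (C7′ hydroxyl)
Product: 24 ester of acid 23 with the C7′ hydroxyl of 20
Conditions: i-PrN=C=Ni-Pr, DMAP, CH2Cl2, 0 °C → rt
Reagents that add atoms: none
Why: Steglich esterification joins the two halves through O7′ without touching any stereocentre.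

**Step 16**
Reactants: 24 allylic ester
Product: 27 open-chain (9′S,9a′S) acid with the new C9′–C9a′ bond and an E-CH=CH–CH2OBn group on C9′, via bis(silyl ketene acetal) 25 (not isolated), via trimethylsilyl ester 26 (not isolated)
Conditions: LiN(i-Pr)2 (3 equiv), THF–DMPU, −78 °C; Me3SiCl; −78 °C → rt; aq. NaH2PO4, THF
Reagents that add atoms: none
Why: In this Ireland–Claisen rearrangement enolisation in THF–DMPU gives the Z-silyl ketene acetal, which pairs with the E-alkene in a chair that keeps C6′H2OBn equatorial, so C7′ (S) is relayed to C9′ (S), the geometry pair sets the syn C9a′ (S), the A(1,3)-locked C1′ centre favours the same face, and the methyl ester is merely silylated and returns on work-up.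

**Step 17**
Reactants: 27 acid
Product: 30 tert-butyl carbamate with N5′ on C9a′, via acyl azide 28 (not isolated), via isocyanate 29 (not isolated)
Conditions: (PhO)2P(O)N3, Et3N, PhMe, rt → 90 °C; t-BuOH, CuCl (cat.), 60 °C
Reagents that add atoms: diphenylphosphoryl azide, [N-]=[N+]=NP(=O)(Oc1ccccc1)Oc1ccccc1; tert-butanol, CC(C)(C)O
Why: In the Curtius rearrangement C9a′ migrates from carbon to nitrogen with retention, and CuCl helps tert-butanol capture the hindered isocyanate.

**Step 18**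
Reactants: 30 carbamate methyl ester
Product: 32 seco acid with free C9a carboxyl and free (7R) hydroxyl, via silyl ether acid 31 (not isolated)
Conditions: LiOH, THF–MeOH–H2O, rt; then 1 M HCl to pH 2, rt
Reagents that add atoms: lithium hydroxide, [Li+].[OH-]
Why: Saponification followed in the same flask by dilute-acid cleavage of the unhindered allylic triethylsilyl ether should leave the Boc group and the flanked TBS ethers in place.

**Step 19**
Reactants: 32 seco acid
Product: 34 20-membered (7R,8E) allylic macrolactone, via nitrobenzoic mixed anhydride 33 (not isolated)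
Conditions: 2-methyl-6-nitrobenzoic anhydride, DMAP, CH2Cl2 (high dilution, slow addition), rt
Reagents that add atoms: none
Why: Shiina macrolactonisation closes a strain-free 20-membered ring at room temperature by acyl transfer to O7, so C7 keeps its configuration.

**Step 20**
Reactants: 34 20-membered allylic macrolactone
Product: 37 16-membered carbocyclic (9R,9aR) acid with CO2H on C9a and E-CH=CH–CH2OBn on C9, via Z-silyl ketene acetal 35 (not isolated), via trimethylsilyl ester 36 (not isolated)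
Conditions: LiN(i-Pr)2 (3.5 equiv), THF–DMPU, −78 °C; Me3SiCl, −78 °C → rt, then 45 °C; aq. citric acid, THF
Reagents that add atoms: none
Why: After the carbamate N–H, the base removes a C9a proton and Me3SiCl traps the Z-silyl ketene acetal 35, which undergoes a concerted suprafacial [3,3] shift in which C9–C9a forms as C7–O breaks, giving silyl ester 36 and then acid 37 on hydrolysis. The closest known reaction type is the Ireland–Claisen ring contraction of macrocyclic allylic lactones to carbocycles four atoms smaller. The 16-membered ring is therefore closed by transannular contraction of the 20-membered lactone through an embedded six-atom chair rather than by end-to-end cyclisation, and the carboxyl group and the C8=C7–C6 chain are turned out of the new ring. C9 (R) is fixed by 1,3-chirality transfer from C7 (R), because the chair that keeps C6H2OBn equatorial exposes one alkene face only and leads to the E-alkene. C9a (R) is fixed relative to C9 by the E-alkene/Z-ketene acetal pairing, which gives the 2,3-syn acid, that is the trans H9/H9a relation once CO2H becomes N5. The step needs Z-selective enolisation (secured by DMPU), chair over boat (secured by the equatorial C1/C10 pair and the slack of the large ring) and dominance of C7 over the A(1,3)-locked C1 centre, whose own bias would turn the bulky C2 arm away from the allyl terminus; that dominance rests on the 1,3-diaxial clash between an axial CH2OBn and OSiMe3 in the alternative chair, and no other group in 34 can rearrange.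

**Step 21**
Reactants: 37 acid
Product: 40 bis(tert-butyl carbamate) with N5 on C9a and N5′ on C9a′, via acyl azide 38 (not isolated), via isocyanate 39 (not isolated)
Conditions: (PhO)2P(O)N3, Et3N, PhMe, rt → 90 °C; t-BuOH, CuCl (cat.), 60 °C
Reagents that add atoms: diphenylphosphoryl azide, [N-]=[N+]=NP(=O)(Oc1ccccc1)Oc1ccccc1; tert-butanol, CC(C)(C)O
Why: A second Curtius rearrangement exchanges the carboxyl group for N5 with retention at C9a.

**Step 22**
Reactants: 40 bis-carbamate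
Product: 41 saturated tetraol (C4, C6, C4′ and C6′ hydroxyls free)
Conditions: H2 (4 bar), Pd(OH)2/C, EtOH–EtOAc, rt
Reagents that add atoms: none
Why: Catalytic hydrogenation saturates both exocyclic E-alkenes and hydrogenolysis removes the four benzyl ethers, while the Boc and TBS groups are inert.

**Step 23**
Reactants: 41 tetraol
Product: 42 tetrakis(methanesulfonate) of 41
Conditions: MsCl, Et3N, CH2Cl2, −10 °C
Reagents that add atoms: methanesulfonyl chloride, CS(=O)(=O)Cl
Why: Standard mesylation activates the four primary carbons, and the hindered carbamate N–H groups do not compete.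

**Step 24**
Reactants: 42 tetramesylate
Product: 44 bis-quinolizidine diol (2S,2′S carbinols), via diammonium dichloride 43 (not isolated)
Conditions: HCl (3 M in MeOH), 0 → 40 °C; evaporate; K2CO3, NaI (cat.), MeCN (dilute), 60 °C
Reagents that add atoms: none
Why: Acidolysis removes both Boc and both TBS groups, and on basification each primary amine closes its two rings by 6-exo-tet intramolecular SN2 displacement (double N-alkylation, the standard quinolizidine closure), which touches no stereocentre.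

**Step 25**
Reactants: 44 diol
Product: 45 target CNP0268544.1
Conditions: CF3CO2H (2 equiv), Dess–Martin periodinane, CH2Cl2, 0 °C → rt; cold aq. NaHCO3
Reagents that add atoms: none
Why: Dess–Martin oxidation of the bis-ammonium salt converts both equatorial carbinols into ketones without free base, so N-oxidation, enolisation and retro-Michael opening at the labile C1/C3 centres of unit 1 should be avoided.

**Compound list**
1 | methyl (R)-3-hydroxy-2-methylpropanoate | C[C@@H](C(=O)OC)CO | starting material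
2 | methyl (R)-3-(benzyloxy)-2-methylpropanoate | C[C@@H](C(=O)OC)COCc1ccccc1 | intermediate
3 | (R)-3-(benzyloxy)-2-methylpropanal | C[C@@H](C=O)COCc1ccccc1 | intermediate
4 | non-8-enoic acid | C=CCCCCCCC(=O)O | starting material
5 | (R)-4-benzyl-1,3-oxazolidin-2-one | O=C1N[C@H](Cc2ccccc2)CO1 | starting material
6 | non-8-enoic pivalic anhydride | C=CCCCCCCC(=O)OC(=O)C(C)(C)C | intermediate
7 | (R)-4-benzyl-3-(non-8-enoyl)-1,3-oxazolidin-2-one | C=CCCCCCCC(=O)N1[C@H](Cc2ccccc2)COC1=O | intermediate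
8 | Z-dibutylboron enolate of 7 | C=CCCCCC/C=C(\OB(CCCC)CCCC)N1[C@H](Cc2ccccc2)COC1=O | intermediate
9 | syn aldol adduct (2R,3S,4R) | O=C(N1[C@H](Cc2ccccc2)COC1=O)[C@@H]([C@@H](O)[C@H](C)COCc2ccccc2)CCCCCC=C | intermediate
10 | TBS ether of 9 | O=C(N1[C@H](Cc2ccccc2)COC1=O)[C@@H]([C@@H](O[Si](C)(C)C(C)(C)C)[C@H](C)COCc2ccccc2)CCCCCC=C | intermediate
11 | (2R,3S,4R) acid | OC(=O)[C@@H]([C@@H](O[Si](C)(C)C(C)(C)C)[C@H](C)COCc1ccccc1)CCCCCC=C | intermediate
12 | isobutyl carbonic anhydride of 11 | CC(C)COC(=O)OC(=O)[C@@H]([C@@H](O[Si](C)(C)C(C)(C)C)[C@H](C)COCc1ccccc1)CCCCCC=C | intermediate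
13 | α-diazoketone | [N-]=[N+]=CC(=O)[C@@H]([C@@H](O[Si](C)(C)C(C)(C)C)[C@H](C)COCc1ccccc1)CCCCCC=C | intermediate
14 | ketene | O=C=C[C@@H]([C@@H](O[Si](C)(C)C(C)(C)C)[C@H](C)COCc1ccccc1)CCCCCC=C | intermediate
15 | homologated methyl ester (C1 S, C2 R, C3 R) | COC(=O)C[C@@H]([C@@H](O[Si](C)(C)C(C)(C)C)[C@H](C)COCc1ccccc1)CCCCCC=C | intermediate
16 | (S)-benzyl glycidyl ether | C1O[C@@H]1COCc2ccccc2 | starting material
17 | (S)-1-(benzyloxy)but-3-en-2-ol | C=C[C@H](O)COCc1ccccc1 | intermediate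
18 | (R)-benzyl glycidyl ether | C1O[C@H]1COCc2ccccc2 | starting material
19 | (R)-1-(benzyloxy)but-3-en-2-ol | C=C[C@@H](O)COCc1ccccc1 | intermediate
20 | E-allylic alcohol, 7′S | COC(=O)C[C@@H]([C@@H](O[Si](C)(C)C(C)(C)C)[C@H](C)COCc1ccccc1)CCCCC/C=C/[C@H](O)COCc1ccccc1 | intermediate
21 | E-allylic alcohol, 7R | COC(=O)C[C@@H]([C@@H](O[Si](C)(C)C(C)(C)C)[C@H](C)COCc1ccccc1)CCCCC/C=C/[C@@H](O)COCc1ccccc1 | intermediate
22 | triethylsilyl ether of 21 | COC(=O)C[C@@H]([C@@H](O[Si](C)(C)C(C)(C)C)[C@H](C)COCc1ccccc1)CCCCC/C=C/[C@@H](O[Si](CC)(CC)CC)COCc1ccccc1 | intermediate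
23 | acid from 22 | OC(=O)C[C@@H]([C@@H](O[Si](C)(C)C(C)(C)C)[C@H](C)COCc1ccccc1)CCCCC/C=C/[C@@H](O[Si](CC)(CC)CC)COCc1ccccc1 | intermediate
24 | ester of 23 with O7′ of 20 | COC(=O)C[C@@H]([C@@H](O[Si](C)(C)C(C)(C)C)[C@H](C)COCc1ccccc1)CCCCC/C=C/[C@H](OC(=O)C[C@@H]([C@@H](O[Si](C)(C)C(C)(C)C)[C@H](C)COCc1ccccc1)CCCCC/C=C/[C@@H](O[Si](CC)(CC)CC)COCc1ccccc1)COCc1ccccc1 | intermediate
25 | bis(silyl ketene acetal), allylic one Z | COC(O[Si](C)(C)C)=C[C@@H]([C@@H](O[Si](C)(C)C(C)(C)C)[C@H](C)COCc1ccccc1)CCCCC/C=C/[C@H](O/C(O[Si](C)(C)C)=C/[C@@H]([C@@H](O[Si](C)(C)C(C)(C)C)[C@H](C)COCc1ccccc1)CCCCC/C=C/[C@@H](O[Si](CC)(CC)CC)COCc1ccccc1)COCc1ccccc1 | intermediate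
26 | rearranged trimethylsilyl ester | COC(O[Si](C)(C)C)=C[C@@H]([C@@H](O[Si](C)(C)C(C)(C)C)[C@H](C)COCc1ccccc1)CCCCC[C@@H](/C=C/COCc1ccccc1)[C@H](C(=O)O[Si](C)(C)C)[C@@H]([C@@H](O[Si](C)(C)C(C)(C)C)[C@H](C)COCc1ccccc1)CCCCC/C=C/[C@@H](O[Si](CC)(CC)CC)COCc1ccccc1 | intermediate
27 | (9′S,9a′S) acid | COC(=O)C[C@@H]([C@@H](O[Si](C)(C)C(C)(C)C)[C@H](C)COCc1ccccc1)CCCCC[C@@H](/C=C/COCc1ccccc1)[C@H](C(=O)O)[C@@H]([C@@H](O[Si](C)(C)C(C)(C)C)[C@H](C)COCc1ccccc1)CCCCC/C=C/[C@@H](O[Si](CC)(CC)CC)COCc1ccccc1 | intermediate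
28 | acyl azide of 27 | COC(=O)C[C@@H]([C@@H](O[Si](C)(C)C(C)(C)C)[C@H](C)COCc1ccccc1)CCCCC[C@@H](/C=C/COCc1ccccc1)[C@H](C(=O)N=[N+]=[N-])[C@@H]([C@@H](O[Si](C)(C)C(C)(C)C)[C@H](C)COCc1ccccc1)CCCCC/C=C/[C@@H](O[Si](CC)(CC)CC)COCc1ccccc1 | intermediate
29 | C9a′ isocyanate | COC(=O)C[C@@H]([C@@H](O[Si](C)(C)C(C)(C)C)[C@H](C)COCc1ccccc1)CCCCC[C@@H](/C=C/COCc1ccccc1)[C@H](N=C=O)[C@@H]([C@@H](O[Si](C)(C)C(C)(C)C)[C@H](C)COCc1ccccc1)CCCCC/C=C/[C@@H](O[Si](CC)(CC)CC)COCc1ccccc1 | intermediate
30 | C9a′ tert-butyl carbamate | COC(=O)C[C@@H]([C@@H](O[Si](C)(C)C(C)(C)C)[C@H](C)COCc1ccccc1)CCCCC[C@@H](/C=C/COCc1ccccc1)[C@H](NC(=O)OC(C)(C)C)[C@@H]([C@@H](O[Si](C)(C)C(C)(C)C)[C@H](C)COCc1ccccc1)CCCCC/C=C/[C@@H](O[Si](CC)(CC)CC)COCc1ccccc1 | intermediate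
31 | acid still bearing the triethylsilyl ether | OC(=O)C[C@@H]([C@@H](O[Si](C)(C)C(C)(C)C)[C@H](C)COCc1ccccc1)CCCCC[C@@H](/C=C/COCc1ccccc1)[C@H](NC(=O)OC(C)(C)C)[C@@H]([C@@H](O[Si](C)(C)C(C)(C)C)[C@H](C)COCc1ccccc1)CCCCC/C=C/[C@@H](O[Si](CC)(CC)CC)COCc1ccccc1 | intermediate
32 | seco acid | OC(=O)C[C@@H]([C@@H](O[Si](C)(C)C(C)(C)C)[C@H](C)COCc1ccccc1)CCCCC[C@@H](/C=C/COCc1ccccc1)[C@H](NC(=O)OC(C)(C)C)[C@@H]([C@@H](O[Si](C)(C)C(C)(C)C)[C@H](C)COCc1ccccc1)CCCCC/C=C/[C@@H](O)COCc1ccccc1 | intermediate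
33 | 2-methyl-6-nitrobenzoic mixed anhydride of 32 | Cc1cccc([N+](=O)[O-])c1C(=O)OC(=O)C[C@@H]([C@@H](O[Si](C)(C)C(C)(C)C)[C@H](C)COCc1ccccc1)CCCCC[C@@H](/C=C/COCc1ccccc1)[C@H](NC(=O)OC(C)(C)C)[C@@H]([C@@H](O[Si](C)(C)C(C)(C)C)[C@H](C)COCc1ccccc1)CCCCC/C=C/[C@@H](O)COCc1ccccc1 | intermediate
34 | 20-membered (7R,8E) allylic macrolactone | O=C1C[C@@H]([C@@H](O[Si](C)(C)C(C)(C)C)[C@H](C)COCc2ccccc2)CCCCC[C@@H](/C=C/COCc2ccccc2)[C@H](NC(=O)OC(C)(C)C)[C@@H]([C@@H](O[Si](C)(C)C(C)(C)C)[C@H](C)COCc2ccccc2)CCCCC/C=C/[C@H](COCc2ccccc2)O1 | intermediate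
35 | Z-silyl ketene acetal (N-silylated) | C[Si](C)(C)O/C1=C\[C@@H]([C@@H](O[Si](C)(C)C(C)(C)C)[C@H](C)COCc2ccccc2)CCCCC[C@@H](/C=C/COCc2ccccc2)[C@H](N([Si](C)(C)C)C(=O)OC(C)(C)C)[C@@H]([C@@H](O[Si](C)(C)C(C)(C)C)[C@H](C)COCc2ccccc2)CCCCC/C=C/[C@H](COCc2ccccc2)O1 | intermediate
36 | ring-contracted trimethylsilyl ester | C[Si](C)(C)OC(=O)[C@H]1[C@@H]([C@@H](O[Si](C)(C)C(C)(C)C)[C@H](C)COCc2ccccc2)CCCCC[C@@H](/C=C/COCc2ccccc2)[C@H](N([Si](C)(C)C)C(=O)OC(C)(C)C)[C@@H]([C@@H](O[Si](C)(C)C(C)(C)C)[C@H](C)COCc2ccccc2)CCCCC[C@@H]1/C=C/COCc2ccccc2 | intermediate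
37 | 16-membered carbocyclic (9R,9aR) acid | OC(=O)[C@H]1[C@@H]([C@@H](O[Si](C)(C)C(C)(C)C)[C@H](C)COCc2ccccc2)CCCCC[C@@H](/C=C/COCc2ccccc2)[C@H](NC(=O)OC(C)(C)C)[C@@H]([C@@H](O[Si](C)(C)C(C)(C)C)[C@H](C)COCc2ccccc2)CCCCC[C@@H]1/C=C/COCc2ccccc2 | intermediate
38 | acyl azide of 37 | [N-]=[N+]=NC(=O)[C@H]1[C@@H]([C@@H](O[Si](C)(C)C(C)(C)C)[C@H](C)COCc2ccccc2)CCCCC[C@@H](/C=C/COCc2ccccc2)[C@H](NC(=O)OC(C)(C)C)[C@@H]([C@@H](O[Si](C)(C)C(C)(C)C)[C@H](C)COCc2ccccc2)CCCCC[C@@H]1/C=C/COCc2ccccc2 | intermediate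
39 | C9a isocyanate | O=C=N[C@H]1[C@@H]([C@@H](O[Si](C)(C)C(C)(C)C)[C@H](C)COCc2ccccc2)CCCCC[C@@H](/C=C/COCc2ccccc2)[C@H](NC(=O)OC(C)(C)C)[C@@H]([C@@H](O[Si](C)(C)C(C)(C)C)[C@H](C)COCc2ccccc2)CCCCC[C@@H]1/C=C/COCc2ccccc2 | intermediate
40 | bis(tert-butyl carbamate) | CC(C)(C)OC(=O)N[C@H]1[C@@H]([C@@H](O[Si](C)(C)C(C)(C)C)[C@H](C)COCc2ccccc2)CCCCC[C@@H](/C=C/COCc2ccccc2)[C@H](NC(=O)OC(C)(C)C)[C@@H]([C@@H](O[Si](C)(C)C(C)(C)C)[C@H](C)COCc2ccccc2)CCCCC[C@@H]1/C=C/COCc2ccccc2 | intermediate
41 | saturated tetraol | CC(C)(C)OC(=O)N[C@H]1[C@@H]([C@@H](O[Si](C)(C)C(C)(C)C)[C@H](C)CO)CCCCC[C@@H](CCCO)[C@H](NC(=O)OC(C)(C)C)[C@@H]([C@@H](O[Si](C)(C)C(C)(C)C)[C@H](C)CO)CCCCC[C@@H]1CCCO | intermediate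
42 | tetramesylate | CC(C)(C)OC(=O)N[C@H]1[C@@H]([C@@H](O[Si](C)(C)C(C)(C)C)[C@H](C)COS(C)(=O)=O)CCCCC[C@@H](CCCOS(C)(=O)=O)[C@H](NC(=O)OC(C)(C)C)[C@@H]([C@@H](O[Si](C)(C)C(C)(C)C)[C@H](C)COS(C)(=O)=O)CCCCC[C@@H]1CCCOS(C)(=O)=O | intermediate
43 | diammonium dichloride, diol tetramesylate | [Cl-].[Cl-].[NH3+][C@H]1[C@@H]([C@@H](O)[C@H](C)COS(C)(=O)=O)CCCCC[C@@H](CCCOS(C)(=O)=O)[C@H]([NH3+])[C@@H]([C@@H](O)[C@H](C)COS(C)(=O)=O)CCCCC[C@@H]1CCCOS(C)(=O)=O | intermediate
44 | bis-quinolizidine diol | C[C@@H]1CN2CCC[C@H]3CCCCC[C@@H]4[C@@H](O)[C@H](C)CN5CCC[C@H](CCCCC[C@H]([C@H]1O)[C@@H]32)[C@@H]45 | intermediate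
45 | CNP0268544.1 | C[C@@H]1CN2CCC[C@H]3CCCCC[C@@H]4C(=O)[C@H](C)CN5CCC[C@H](CCCCC[C@H](C1=O)[C@@H]32)[C@@H]45 | target

**Counts**
- Total step count: 25.
- Longest linear sequence: 21 steps (steps 1, 2, 4–8 and 12–25, from 1 to 45).

**Steps most likely to fail**

Step 20. Diastereoselection may erode in three ways:
- Z-enolisation inside the ring may be incomplete.
- Some material may leak through a boat.
- The A(1,3)-locked C1 centre has a facial preference that opposes the chair directed by C7.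

The fallback replaces substrate control of the enolate face by reagent control, using the known chiral-boron variant of the ester enolate Claisen, which has also been applied to macrolactone ring contraction. It sets out from 34. The bromoborane made from (S,S)-1,2-diphenylethane-1,2-diamine bis[3,5-bis(trifluoromethyl)benzenesulfonamide] and BBr3, with i-Pr2NEt in CH2Cl2 at −78 °C, should give the chiral boron ketene acetal F1. Between −20 and 4 °C this should rearrange to the acyloxyborane F2, and aqueous work-up rejoins the route at 37. The antipodal controller is taken if a trial shows the drawn one to be mismatched with C7.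

Step 24. The flanked C2/C2′ silyl ethers may be cleaved too slowly under conditions that the primary mesylates survive, so solvolysis or partial cyclisation may intervene. The fallback separates deprotection from activation. It sets out from 41, where methanolic HCl can be forced as needed because no sulfonate is present, and this should give the diamino hexaol dihydrochloride F3. Appel-type cyclodehydration (PPh3, CBr4, Et3N, CH2Cl2–MeCN) then activates only the four primary alcohols in the presence of the amines, closes all four rings and rejoins the route at 44.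

Step 22. The two allylic C6–O and C6′–O bonds may undergo hydrogenolysis on palladium before the alkenes are saturated, which would remove the oxygen needed later as a leaving group. The fallback sets out from 40. Diimide (2-nitrobenzenesulfonyl hydrazide, Et3N, CH2Cl2, rt) should reduce both alkenes without touching C–O bonds to give the saturated tetrabenzyl ether F4. Ordinary hydrogenolysis (H2, Pd(OH)2/C, EtOH) then rejoins the route at 41.

**Further compounds**
F1 | step 20 | chiral boron ketene acetal of 34 | O=S(=O)(c4cc(C(F)(F)F)cc(C(F)(F)F)c4)N3B(O/C1=C\[C@@H]([C@@H](O[Si](C)(C)C(C)(C)C)[C@H](C)COCc2ccccc2)CCCCC[C@@H](/C=C/COCc2ccccc2)[C@H](NC(=O)OC(C)(C)C)[C@@H]([C@@H](O[Si](C)(C)C(C)(C)C)[C@H](C)COCc2ccccc2)CCCCC/C=C/[C@H](COCc2ccccc2)O1)N(S(=O)(=O)c4cc(C(F)(F)F)cc(C(F)(F)F)c4)[C@@H](c4ccccc4)[C@@H]3c4ccccc4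
F2 | step 20 | ring-contracted acyloxyborane | O=C(OB3N(S(=O)(=O)c4cc(C(F)(F)F)cc(C(F)(F)F)c4)[C@@H](c4ccccc4)[C@H](c4ccccc4)N3S(=O)(=O)c4cc(C(F)(F)F)cc(C(F)(F)F)c4)[C@H]1[C@@H]([C@@H](O[Si](C)(C)C(C)(C)C)[C@H](C)COCc2ccccc2)CCCCC[C@@H](/C=C/COCc2ccccc2)[C@H](NC(=O)OC(C)(C)C)[C@@H]([C@@H](O[Si](C)(C)C(C)(C)C)[C@H](C)COCc2ccccc2)CCCCC[C@@H]1/C=C/COCc2ccccc2
F3 | step 24 | diamino hexaol dihydrochloride | Cl.Cl.N[C@H]1[C@@H]([C@@H](O)[C@H](C)CO)CCCCC[C@@H](CCCO)[C@H](N)[C@@H]([C@@H](O)[C@H](C)CO)CCCCC[C@@H]1CCCO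
F4 | step 22 | saturated tetrabenzyl ether | CC(C)(C)OC(=O)N[C@H]1[C@@H]([C@@H](O[Si](C)(C)C(C)(C)C)[C@H](C)COCc2ccccc2)CCCCC[C@@H](CCCOCc2ccccc2)[C@H](NC(=O)OC(C)(C)C)[C@@H]([C@@H](O[Si](C)(C)C(C)(C)C)[C@H](C)COCc2ccccc2)CCCCC[C@@H]1CCCOCc2ccccc2
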